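**Retrosynthetic overview**
- The target is the nonadecyl ester of 3-(4-hydroxyphenyl)propanoic acid. It has no stereocentre and its only ring is a purchased benzene ring, so no ring is formed; the only ring event is the opening of tetrahydrofuran.
- Key disconnection: C4–C5 of the nonadecyl chain (C1 = OCH2). This gives a pentadecyl nucleophile (C5–C19) and a C1–C4 electrophile still attached to the ester oxygen.
- Enabling feature: the ester alkyl oxygen plus chain carbons C1–C4 are, atom for atom, the O1/C2–C5 ring of tetrahydrofuran. O-Acylation of that ring makes the ring α-carbon that becomes C4 electrophilic, so acid chloride, tetrahydrofuran and pentadecyl Grignard reagent can be joined in one flask, forming the ester C(=O)–O bond and the C4–C5 bond in the same operation.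
- The phenol is carried as a benzyl ether and freed last by hydrogenolysis. The acid chloride and the Grignard reagent are each one step from purchased materials.

Key step: step 3

Assumption: 3-[4-(benzyloxy)phenyl]propanoic acid, 1-bromopentadecane and anhydrous tetrahydrofuran are taken as purchased materials.

Step 1
Reactants: 1 3-[4-(benzyloxy)phenyl]propanoic acid
Product: 2 3-[4-(benzyloxy)phenyl]propanoyl chloride
Conditions: (COCl)2 (1.3 equiv), DMF (cat.), CH2Cl2, 0 °C → rt; volatiles removed in vacuo, used crude
Reagents that add atoms: oxalyl chloride, ClC(=O)C(=O)Cl
Why: Acid chloride formation through the catalytic Vilsmeier-type chloroiminium species; the benzyl aryl ether is inert and all by-products are gases.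

Step 2
Reactants: 3 1-bromopentadecane
Product: 4 pentadecylmagnesium bromide (about 0.5 M solution, titrated)
Conditions: Mg turnings (1.5 equiv), I2 (cat.), 2-MeTHF, slow addition, 40–50 °C
Reagents that add atoms: magnesium, [Mg]
Why: Grignard reagent formation by insertion of magnesium into a primary C–Br bond; slow addition at moderate dilution should keep Wurtz coupling low.

Step 3
Reactants: 2 3-[4-(benzyloxy)phenyl]propanoyl chloride; 5 tetrahydrofuran (reactant and solvent); 4 pentadecylmagnesium bromide
Product: 9 nonadecyl 3-[4-(benzyloxy)phenyl]propanoate, via acyl iodide 6 (not isolated), via O-acyloxolanium iodide 7 (not isolated), via 4-iodobutyl ester 8 (not isolated)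
Conditions: (i) LiI (1.1 equiv, anhydrous), THF, 0 °C → rt (to 40 °C if needed), dark, until the acyl halide is consumed; (ii) CuI (5 mol%), NMP (4 equiv), then 4 (1.2 equiv, added over 1 h), −10 → 0 °C; aq NH4Cl/NH3 work-up
Reagents that add atoms: lithium iodide, [Li+].[I-] (its iodine is carried only by 6, 7 and 8 and is not retained in 9)
Why: Stage (i) is the acylative cleavage of a cyclic ether by an acyl iodide: chloride/iodide exchange on 2 gives 6, the ring oxygen of 5 is acylated to the oxolanium salt 7, and iodide opens 7 by SN2 attack at a ring α-carbon to give 8; because 5 is the solvent, all acyl halide should be consumed before any organometallic enters the flask. Stage (ii) is a copper-catalysed Kumada-type alkyl–alkyl coupling: the alkylcuprate formed from 4 and CuI displaces the primary iodide of 8 (SN2-type oxidative addition, then reductive elimination) and forms C4–C5 of the nonadecyl chain. Both stages are established reaction types, for acyl chlorides plus iodide with tetrahydrofuran and for ω-halo esters with primary alkyl Grignard reagents, so the step telescopes known chemistry into one flask. No ring is closed (one is opened) and no stereocentre is formed. The selectivity needed is substitution at C–I in preference to addition to the ester carbonyl; the primary iodide, the copper catalyst with NMP as co-solvent, slow addition of 4 and the low temperature should secure it, and regiochemistry is no issue because 5 is symmetrical. The lithium halides left from stage (i) should keep the copper(I) catalyst in solution.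

Step 4
Reactants: 9 nonadecyl 3-[4-(benzyloxy)phenyl]propanoate
Product: 10 nonadecyl 3-(4-hydroxyphenyl)propanoate
Conditions: H2 (1 atm), 10% Pd/C, EtOAc/THF, rt; filtration, recrystallisation
Reagents that add atoms: none
Why: Palladium-catalysed hydrogenolysis of a benzyl aryl ether; the saturated alkyl ester and the arene should be inert at 1 atm and room temperature.

**Compound list**
1 | 3-[4-(benzyloxy)phenyl]propanoic acid | OC(=O)CCc1ccc(OCc2ccccc2)cc1 | starting material
2 | 3-[4-(benzyloxy)phenyl]propanoyl chloride | ClC(=O)CCc1ccc(OCc2ccccc2)cc1 | intermediate
3 | 1-bromopentadecane | CCCCCCCCCCCCCCCBr | starting material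
4 | pentadecylmagnesium bromide | CCCCCCCCCCCCCCC[Mg]Br | intermediate
5 | tetrahydrofuran (oxolane) | C1CCOC1 | starting material
6 | 3-[4-(benzyloxy)phenyl]propanoyl iodide | IC(=O)CCc1ccc(OCc2ccccc2)cc1 | intermediate
7 | 1-{3-[4-(benzyloxy)phenyl]propanoyl}oxolan-1-ium iodide | O=C(CCc1ccc(OCc2ccccc2)cc1)[O+]1CCCC1.[I-] | intermediate
8 | 4-iodobutyl 3-[4-(benzyloxy)phenyl]propanoate | ICCCCOC(=O)CCc1ccc(OCc2ccccc2)cc1 | intermediate
9 | nonadecyl 3-[4-(benzyloxy)phenyl]propanoate | CCCCCCCCCCCCCCCCCCCOC(=O)CCc1ccc(OCc2ccccc2)cc1 | intermediate
10 | nonadecyl 3-(4-hydroxyphenyl)propanoate | CCCCCCCCCCCCCCCCCCCOC(=O)CCc1ccc(O)cc1 | target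

Total step count: 4
Longest linear sequence: 3 steps (1 → 3 → 4, or 2 → 3 → 4)

**Steps most likely to fail**

1. Step 3. In the copper stage, addition of the Grignard reagent to the ester carbonyl, or iodine–magnesium exchange followed by homocoupling, may outrun the substitution; an incomplete ring-opening would also leave acyl halide to be attacked by the Grignard reagent. The fallback sets out from 2 and comes back to the route at 10. Acid chloride 2 would be esterified with pent-4-en-1-ol (Et3N, cat. DMAP, CH2Cl2, 0 °C → rt) to pent-4-en-1-yl 3-[4-(benzyloxy)phenyl]propanoate F1. Cross-metathesis of F1 with 1-hexadecene (3 equiv, Grubbs second-generation catalyst, CH2Cl2, 40 °C) should form the same C4–C5 bond as an alkene, (4E)-nonadec-4-en-1-yl 3-[4-(benzyloxy)phenyl]propanoate F2; the E isomer is drawn, and any Z isomer converges in the next operation. Hydrogenation (H2, Pd/C, EtOAc) should then saturate the alkene and cleave the benzyl ether together, giving 10.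

2. Step 2. Wurtz-type homocoupling on the magnesium surface and sluggish initiation may lower the titre, and unreacted bromide would then compete in the copper stage. The fallback sets out from 3 and comes back to the route at 9. Zinc dust (activated with cat. I2) in DMA at 80 °C should insert into 3 to give pentadecylzinc bromide F3, a reagent that is compatible with esters. Iodide 8 would be made as in stage (i) of step 3 but isolated (aq Na2S2O3/NaHCO3 work-up, short silica column). A palladium-catalysed alkyl–alkyl Negishi coupling of F3 with 8 (Pd2(dba)3, tricyclopentylphosphine, N-methylimidazole, THF/NMP, 80 °C) should then give 9.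

3. Step 4. The hydrogenolysis may stall through poisoning of the catalyst by traces of iodide or copper carried over from step 3, or through low solubility of the waxy substrate. The fallback sets out from 9 and comes back to the route at 10. Saponification of 9 (KOH, EtOH/H2O, reflux; acid 1 is recovered on acidification) should give nonadecan-1-ol F4. Fischer esterification of F4 with purchased, unprotected 3-(4-hydroxyphenyl)propanoic acid (TsOH cat., toluene, Dean–Stark) should then give 10, since the phenol is not acylated under these conditions.

**Further compounds**
F1 | step 3 | pent-4-en-1-yl 3-[4-(benzyloxy)phenyl]propanoate | C=CCCCOC(=O)CCc1ccc(OCc2ccccc2)cc1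
F2 | step 3 | (4E)-nonadec-4-en-1-yl 3-[4-(benzyloxy)phenyl]propanoate | CCCCCCCCCCCCCC/C=C/CCCOC(=O)CCc1ccc(OCc2ccccc2)cc1
F3 | step 2 | pentadecylzinc bromide | CCCCCCCCCCCCCCC[Zn]Br
F4 | step 4 | nonadecan-1-ol | CCCCCCCCCCCCCCCCCCCO
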